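Compound numbers are those of the steps and of the compound list at the end.

## Analysis of the target

Dehydroglyasperin C (19) is an isoflav-3-ene: benzo ring A (C4a, C5–C8, C8a) is fused to a 2H-pyran ring C (O1, C2H2, C3=C4), and C3 carries the 2,4-dihydroxyphenyl ring B. Ring A keeps a single hydrogen (C8); C5, C6 and C7 carry, in a row, a methoxy group, a 3-methylbut-2-enyl (prenyl) group and a hydroxyl. There is no stereocentre, and because C3=C4 is endocyclic there is no alkene geometry to set, so the problems are regiochemistry, chemoselectivity and the oxidation level of ring C. The C3=C4 bond is an electron-rich styrene: protonation gives a C4 cation stabilised by O1 and by the C5 and C7 oxygens, which the C2' hydroxyl can trap to a pterocarpan. Acid can also add the C7 phenol to the prenyl double bond (dimethylchroman), and the free triphenol oxidises easily in basic, aerated media. The hard part is therefore to put three different groups on adjacent carbons of a phloroglucinol-type ring without ambiguity and to form the pyran ring under non-acidic conditions with the C2' oxygen masked to the end. The strategy rests on C4: it is a benzylic CH on C4a, next to C8a which carries O1, the pattern of a salicylaldehyde formyl carbon; once C4 has taken up C3 as a vinyl nucleophile and lost its heteroatom, the ortho-quinone methide spanning O1–C8a–C4a–C4–C3–C2 can close O1 to C2.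

## Retrosynthetic reasoning

19 from 18. The three O–Si bonds are cut last. One kind of silyl ether on all three phenols allows a single buffered fluoride treatment, which is the only deprotection the acid-sensitive isoflavene is expected to tolerate. The silyl group on the C2' oxygen also keeps that oxygen from adding to C4 while ring C is made.

18 from 10 and 15. The C3–C4 and O1–C2 bonds of ring C are cut. This divides the molecule into ring A with C4 (aldehyde 10) and ring B with C2 and C3 (boronic acid 15), two pieces of similar size. C4 is already at the aldehyde oxidation level, so no redox step follows ring closure and the C3=C4 bond appears in place. A cut at C3–C1' would need a preformed chromene and a separate arylation; a cut at C4–C4a would bring back aromatic substitution on ring A with its regiochemical ambiguity. The forward reaction has to condense a hindered, electron-rich aldehyde with a secondary amine, pass the 1-arylvinyl group from boron to the iminium carbon (allylic amine 16), then expel the amine and close O1–C2 through the quinone methide 17.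

10 from 9. The O–Si bond at the later C7 oxygen is cut. This oxygen has to be blocked, because a free para phenoxide would deactivate the iminium ion and give boron a second binding site, while the oxygen next to the formyl group must stay free. The two hydroxyls of 9 differ through the hydrogen bond of one of them to the formyl group.

9 from 8 from 7. The two acetal groups and the O-methyl bond are cut. In 7 the only free phenol is the one that becomes the C5 methoxy group, so methylation needs no selectivity. The acetals then come off to give 9.

7 from 5. The bond between ring A and the prenyl group is cut by an aromatic Claisen transform. Direct C-prenylation of a phloroglucinol ring would not distinguish the ring positions. Delivery from the oxygen that later becomes the methoxy group fixes the site, because that oxygen has only one free ortho carbon; the other carries the formyl group.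

5 from 4, 4 from 2 and 3, 2 from 1. The tertiary allyl ether is traced to the alkyne 4 by semihydrogenation, and the ether O–C bond to the phenol 2 and the tertiary propargyl chloride 3. Phenol 2 comes from symmetric 1 by twofold acetal protection, in which symmetry and the hydrogen bond leave exactly one phenol free.

15 from 14, 13, 12 and 11. The C–B bond is traced back through the pinacol ester 14 to the enol triflate 13 of acetophenone 12, made by silylation of 11. This puts boron on the carbon that bears ring B, which is what places ring B on C3 and not on C2 in the key step.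

## Alternatives that were turned down

Alternative 1: The disconnection is at C3–C1', with a temporary C4–O2' bond. In the forward sense Pd(OAc)2 with Ag2CO3 would couple the 3,4-unsubstituted chromene 7-(tert-butyldimethylsilyloxy)-5-methoxy-6-(3-methylbut-2-enyl)-2H-chromene A2 with 5-(tert-butyldimethylsilyloxy)-2-iodophenol A3. Aryl–palladium addition puts the aryl group on C3, and the phenol oxygen then attacks C4, which gives the cis-fused pterocarpan A1. The benzylic C4–O2' bond of A1 would then have to be broken with loss of H3, followed by desilylation to 19.
- For it: the carbon–carbon bond comes from a well-behaved Heck-type carbopalladation, and the partners A2 and A3 are sturdier than 15. On reagent robustness this alternative is the stronger one.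
- Against it: two stereocentres are built in A1 only to be destroyed. The ring opening is an E1-type scission that passes through the very C4 cation that recloses to A1 or is trapped by other nucleophiles, and H3 is not acidic enough for a base-induced opening. The acid needed is what the prenyl phenol and the product resent. A stoichiometric amount of Ag2CO3 is needed, and the prenyl alkene is a second, if slower, Heck acceptor.
- Comparison: A2 would itself come from 10 by an extra ring-forming step, so the sequence is at least two steps longer. In place of robust coupling partners, the chosen route delivers C3=C4 directly, at the right oxidation level and under weakly basic conditions.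

Alternative 2: The disconnections are C4–C4a and O1–C2, both leading to a three-carbon dialdehyde. In HCl-saturated solvent phloroglucinol A6 and the arylmalondialdehyde 2-[2,4-bis(pivaloyloxy)phenyl]malonaldehyde A5 would condense, a ring carbon of A6 attacking one formyl group of A5 and a phenol oxygen of A6 the other, to give the isoflavylium salt 3-[2,4-bis(pivaloyloxy)phenyl]-5,7-dihydroxychromenylium chloride A4.
- For it: it is the shortest way to the complete carbon skeleton, and the symmetry of A6 removes any regiochemical question from the ring formation. On step economy up to the skeleton it is clearly stronger than the chosen route.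
- Against it: A4 is one oxidation level too high, and hydride would have to add at C2 and not at C4. The C5 methoxy, C6 prenyl and C7 hydroxyl would all have to be set afterwards on the two ring A hydroxyls that A4 carries, which have no carbonyl group to tell them apart, with C6 and C8 equally activated. These late operations would run on an acid- and oxidation-sensitive isoflavene. In addition, A5 is not a stock compound and would have to be prepared first; as an enolised malondialdehyde, A5 is prone to self-condensation in strong acid.
- Comparison: the chosen route spends more steps before ring closure, but it makes every regiochemical decision on a benzaldehyde, where the hydrogen bond and the ortho rule of the Claisen rearrangement decide them.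

Alternative 3: The disconnections are C5–C6 and C4a–C8a, so ring A is built from a chain, the ester (Z)-2-[2,4-bis(triisopropylsilyloxy)phenyl]-5-methoxypent-2-en-4-ynyl 7-methyl-3-oxooct-6-enoate A8. After twofold O-silylation of the keto ester unit of A8, the bis(silyloxy)diene so formed would add across the tethered methoxyalkyne, thermally or with Ph3PAuNTf2, and loss of the silyloxy group at C8a would aromatise ring A to give 2',4'-bis-O-triisopropylsilyl dehydroglyasperin C A7.
- For it: the substitution pattern of ring A is written into the chain of A8, so no aromatic substitution selectivity is needed. Two rings form in one step and the C7 hydroxyl of A7 arrives free. In bonds and rings formed per step it is stronger than the chosen route.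
- Against it: A8 needs a long linear build with a Z-configured trisubstituted enyne and a methoxyalkyne that hydrolyses easily. Diene and alkyne are both electron-rich, so the addition would depend on gold activation. The silyl ketene acetal of an allylic ester is an Ireland–Claisen substrate, and that [3,3] shift (C8 to C4) should compete strongly. Monovalent gold could also bring the ketone oxygen or ring B onto the alkyne.
- Comparison: the key step would be without close analogy on a substrate, A8, that is costly to make. The chosen key step has a direct known counterpart and uses two simple arenes.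

Key step: step 12

Remark on the chemistry: 3-chloro-3-methylbut-1-yne (3) is taken as the purchasable form of the tertiary propargyl unit. Intermediates 6 and 16 are racemic and transient, and 17 is drawn in the geometry that can cyclise.

## Steps

Step 1
Reactants: 1 2,4,6-trihydroxybenzaldehyde
Product: 2 2-hydroxy-4,6-bis(methoxymethoxy)benzaldehyde
Conditions: MOMCl (2.2 equiv), i-Pr2NEt, CH2Cl2, 0 °C to rt
Reagents that add atoms: chloromethyl methyl ether (MOMCl), COCCl
Why: Williamson-type acetal ether formation; the para hydroxyl and one of the two equivalent ortho hydroxyls should react, while the remaining ortho hydroxyl is held in the hydrogen bond to the formyl group and is inert to the amine base.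

Step 2
Reactants: 2 2-hydroxy-4,6-bis(methoxymethoxy)benzaldehyde; 3 3-chloro-3-methylbut-1-yne
Product: 4 2,4-bis(methoxymethoxy)-6-(2-methylbut-3-yn-2-yloxy)benzaldehyde
Conditions: 3 (2 equiv), DBU, CuCl2·2H2O (1 mol %), MeCN, 0 °C to rt
Reagents that add atoms: none
Why: Copper-catalysed propargylic etherification; a copper acetylide ionises the tertiary chloride and the phenoxide attacks the tertiary carbon, so the hindered ether forms without an SN2 step. The hydrogen-bonded phenol is the only nucleophile present.

Step 3
Reactants: 4 2,4-bis(methoxymethoxy)-6-(2-methylbut-3-yn-2-yloxy)benzaldehyde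
Product: 5 2,4-bis(methoxymethoxy)-6-(2-methylbut-3-en-2-yloxy)benzaldehyde
Conditions: H2 (1 atm), Pd/CaCO3 poisoned with Pb(OAc)2, quinoline, EtOAc, rt
Reagents that add atoms: none
Why: Lindlar semihydrogenation of the terminal alkyne to the vinyl group; the aldehyde, the acetals and the aryl ether should not be touched by the poisoned catalyst.

Step 4
Reactants: 5 2,4-bis(methoxymethoxy)-6-(2-methylbut-3-en-2-yloxy)benzaldehyde
Product: 7 2-hydroxy-4,6-bis(methoxymethoxy)-3-(3-methylbut-2-enyl)benzaldehyde, via Claisen dienone 6 (not isolated)
Conditions: PhNEt2, 130 °C
Reagents that add atoms: none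
Why: Aromatic Claisen rearrangement; the [3,3] shift, eased by the gem-dimethyl group, can only reach the one free ortho carbon and turns the tertiary allyl ether into a linear prenyl group, and dienone 6 tautomerises to the phenol. The amine solvent keeps acid away from the new ortho-prenyl phenol.

Step 5
Reactants: 7 2-hydroxy-4,6-bis(methoxymethoxy)-3-(3-methylbut-2-enyl)benzaldehyde
Product: 8 2-methoxy-4,6-bis(methoxymethoxy)-3-(3-methylbut-2-enyl)benzaldehyde
Conditions: MeI, K2CO3, DMF, rt
Reagents that add atoms: iodomethane (MeI), CI
Why: Williamson methylation of the only free phenol; carbonate in a dipolar solvent breaks the hydrogen bond to the formyl group, and no other nucleophilic site is present.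

Step 6
Reactants: 8 2-methoxy-4,6-bis(methoxymethoxy)-3-(3-methylbut-2-enyl)benzaldehyde
Product: 9 2,4-dihydroxy-6-methoxy-5-(3-methylbut-2-enyl)benzaldehyde
Conditions: HCl (1 M in MeOH), 25 °C; NaHCO3 work-up
Reagents that add atoms: none
Why: Acid-catalysed transacetalisation of both methoxymethyl ethers to methanol; acetal cleavage is far easier than protonation of the trisubstituted alkene, and the phenol next to the prenyl group is deactivated by the para formyl group, so chroman formation should stay minor at this temperature.

Step 7
Reactants: 9 2,4-dihydroxy-6-methoxy-5-(3-methylbut-2-enyl)benzaldehyde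
Product: 10 4-(tert-butyldimethylsilyloxy)-2-hydroxy-6-methoxy-5-(3-methylbut-2-enyl)benzaldehyde
Conditions: TBSCl (1.05 equiv), imidazole, CH2Cl2, 0 °C
Reagents that add atoms: tert-butyldimethylsilyl chloride (TBSCl), CC(C)(C)[Si](C)(C)Cl
Why: Site-selective silylation; the para hydroxyl is the more acidic and is not hydrogen-bonded, whereas the ortho hydroxyl is tied to the formyl group and should not react with one equivalent of reagent.

Step 8
Reactants: 11 2,4-dihydroxyacetophenone
Product: 12 1-[2,4-bis(tert-butyldimethylsilyloxy)phenyl]ethanone
Conditions: TBSCl (2.5 equiv), imidazole, DMAP (cat.), DMF, 40 °C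
Reagents that add atoms: tert-butyldimethylsilyl chloride (TBSCl), CC(C)(C)[Si](C)(C)Cl
Why: Exhaustive silylation of both phenols; excess reagent, nucleophilic catalysis and gentle warming are used to force the hydrogen-bonded ortho hydroxyl.

Step 9
Reactants: 12 1-[2,4-bis(tert-butyldimethylsilyloxy)phenyl]ethanone
Product: 13 1-[2,4-bis(tert-butyldimethylsilyloxy)phenyl]ethenyl trifluoromethanesulfonate
Conditions: KN(SiMe3)2, THF, −78 °C; then PhNTf2, −78 to 0 °C
Reagents that add atoms: N-phenylbis(trifluoromethanesulfonimide) (PhNTf2), FC(F)(F)S(=O)(=O)N(c1ccccc1)S(=O)(=O)C(F)(F)F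
Why: Enolate O-sulfonylation; the methyl ketone has a single enolisable position, and trapping at low temperature should outrun silyl transfer from the ortho oxygen.

Step 10
Reactants: 13 1-[2,4-bis(tert-butyldimethylsilyloxy)phenyl]ethenyl trifluoromethanesulfonate
Product: 14 2-{1-[2,4-bis(tert-butyldimethylsilyloxy)phenyl]ethenyl}-4,4,5,5-tetramethyl-1,3,2-dioxaborolane
Conditions: B2pin2, PdCl2(dppf) (3 mol %), KOAc, 1,4-dioxane, 80 °C
Reagents that add atoms: bis(pinacolato)diboron (B2pin2), CC1(C)OB(OC1(C)C)B1OC(C)(C)C(C)(C)O1
Why: Miyaura borylation of an alkenyl triflate; the weak acetate base should suppress Suzuki coupling of 14 with 13 and leave the aryl silyl ethers intact.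

Step 11
Reactants: 14 2-{1-[2,4-bis(tert-butyldimethylsilyloxy)phenyl]ethenyl}-4,4,5,5-tetramethyl-1,3,2-dioxaborolane
Product: 15 1-[2,4-bis(tert-butyldimethylsilyloxy)phenyl]ethenylboronic acid
Conditions: NaIO4, NH4OAc, acetone/H2O, rt
Reagents that add atoms: water, O
Why: Oxidative removal of the pinacol ester; periodate cleaves the pinacol set free in the hydrolysis equilibrium and so drives the ester to the free acid at near-neutral pH. The acid is to be used without long storage.

Step 12
Reactants: 10 4-(tert-butyldimethylsilyloxy)-2-hydroxy-6-methoxy-5-(3-methylbut-2-enyl)benzaldehyde; 15 1-[2,4-bis(tert-butyldimethylsilyloxy)phenyl]ethenylboronic acid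
Product: 18 7,2',4'-tris-O-tert-butyldimethylsilyl dehydroglyasperin C, via allylic dibenzylamine 16 (not isolated), via ortho-quinone methide 17 (not isolated)
Conditions: 15 (1.5 equiv), Bn2NH (0.4 equiv), 1,4-dioxane, 90 °C, Ar
Reagents that add atoms: none
Why: The reaction type is the amine-promoted Petasis borono-Mannich condensation of salicylaldehydes with alkenylboronic acids that ends in a 2H-chromene, run here with a 1-arylvinyl partner. Bn2NH condenses with the formyl group of 10 to an iminium ion held as its phenoxide, and this phenoxide binds the boron of 15 to give a tetracoordinate boronate. Within that complex the 1-arylvinyl group migrates by its boron-bearing carbon to the iminium carbon, which makes the C3–C4 bond of 16 and fixes ring B on C3 because the transfer is ipso. At 90 °C the electron-rich ring pushes out the amine and 16 becomes the ortho-quinone methide 17, in which O1, C8a, C4a, C4, C3 and C2 form a 1-oxatriene. Thermal six-electron oxa-electrocyclisation of 17 joins O1 to the terminal methylene C2 and closes the six-membered pyran ring with re-aromatisation of ring A, while the amine returns to the cycle. No stereocentre survives, since the aminated C4 of 16 is racemic and becomes trigonal again. The step needs chemoselectivity for the one free phenol next to the formyl group, and the substrate secures it: the C7, C2' and C4' oxygens are silylated, so boron can bind only O1 and the C2' oxygen cannot add to C4 of 17.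

Step 13
Reactants: 18 7,2',4'-tris-O-tert-butyldimethylsilyl dehydroglyasperin C
Product: 19 dehydroglyasperin C
Conditions: Bu4NF/AcOH (1:1, 3.5 equiv), THF, 0 °C to rt, Ar
Reagents that add atoms: none
Why: Fluoride cleavage of the three aryl silyl ethers; the acetic acid buffer keeps the medium near neutral, so neither phenoxide oxidation nor acid-induced addition to C3=C4 or to the prenyl group should set in.

## Compound list

1 | 2,4,6-trihydroxybenzaldehyde | O=Cc1c(O)cc(O)cc1O | starting material
2 | 2-hydroxy-4,6-bis(methoxymethoxy)benzaldehyde | O=Cc1c(O)cc(OCOC)cc1OCOC | intermediate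
3 | 3-chloro-3-methylbut-1-yne | C#CC(C)(C)Cl | starting material
4 | 2,4-bis(methoxymethoxy)-6-(2-methylbut-3-yn-2-yloxy)benzaldehyde | O=Cc1c(OCOC)cc(OCOC)cc1OC(C)(C)C#C | intermediate
5 | 2,4-bis(methoxymethoxy)-6-(2-methylbut-3-en-2-yloxy)benzaldehyde | O=Cc1c(OCOC)cc(OCOC)cc1OC(C)(C)C=C | intermediate
6 | 2,4-bis(methoxymethoxy)-5-(3-methylbut-2-enyl)-6-oxocyclohexa-1,3-diene-1-carbaldehyde (racemic Claisen dienone) | O=CC1=C(OCOC)C=C(OCOC)C(CC=C(C)C)C1=O | intermediate (not isolated)
7 | 2-hydroxy-4,6-bis(methoxymethoxy)-3-(3-methylbut-2-enyl)benzaldehyde | O=Cc1c(O)c(CC=C(C)C)c(OCOC)cc1OCOC | intermediate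
8 | 2-methoxy-4,6-bis(methoxymethoxy)-3-(3-methylbut-2-enyl)benzaldehyde | O=Cc1c(OC)c(CC=C(C)C)c(OCOC)cc1OCOC | intermediate
9 | 2,4-dihydroxy-6-methoxy-5-(3-methylbut-2-enyl)benzaldehyde | O=Cc1c(O)cc(O)c(CC=C(C)C)c1OC | intermediate
10 | 4-(tert-butyldimethylsilyloxy)-2-hydroxy-6-methoxy-5-(3-methylbut-2-enyl)benzaldehyde | O=Cc1c(O)cc(O[Si](C)(C)C(C)(C)C)c(CC=C(C)C)c1OC | intermediate
11 | 2,4-dihydroxyacetophenone | CC(=O)c1ccc(O)cc1O | starting material
12 | 1-[2,4-bis(tert-butyldimethylsilyloxy)phenyl]ethanone | CC(=O)c1ccc(O[Si](C)(C)C(C)(C)C)cc1O[Si](C)(C)C(C)(C)C | intermediate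
13 | 1-[2,4-bis(tert-butyldimethylsilyloxy)phenyl]ethenyl trifluoromethanesulfonate | C=C(OS(=O)(=O)C(F)(F)F)c1ccc(O[Si](C)(C)C(C)(C)C)cc1O[Si](C)(C)C(C)(C)C | intermediate
14 | 2-{1-[2,4-bis(tert-butyldimethylsilyloxy)phenyl]ethenyl}-4,4,5,5-tetramethyl-1,3,2-dioxaborolane | C=C(B1OC(C)(C)C(C)(C)O1)c1ccc(O[Si](C)(C)C(C)(C)C)cc1O[Si](C)(C)C(C)(C)C | intermediate
15 | 1-[2,4-bis(tert-butyldimethylsilyloxy)phenyl]ethenylboronic acid | C=C(B(O)O)c1ccc(O[Si](C)(C)C(C)(C)C)cc1O[Si](C)(C)C(C)(C)C | intermediate
16 | 2-{2-[2,4-bis(tert-butyldimethylsilyloxy)phenyl]-1-(dibenzylamino)prop-2-enyl}-5-(tert-butyldimethylsilyloxy)-3-methoxy-4-(3-methylbut-2-enyl)phenol (racemic) | COc1c(C(N(Cc2ccccc2)Cc2ccccc2)C(=C)c2ccc(O[Si](C)(C)C(C)(C)C)cc2O[Si](C)(C)C(C)(C)C)c(O)cc(O[Si](C)(C)C(C)(C)C)c1CC=C(C)C | intermediate (not isolated)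
17 | (Z)-6-{2-[2,4-bis(tert-butyldimethylsilyloxy)phenyl]prop-2-enylidene}-3-(tert-butyldimethylsilyloxy)-5-methoxy-4-(3-methylbut-2-enyl)cyclohexa-2,4-dienone | C=C(c1ccc(O[Si](C)(C)C(C)(C)C)cc1O[Si](C)(C)C(C)(C)C)/C=C1\C(=O)C=C(O[Si](C)(C)C(C)(C)C)C(CC=C(C)C)=C1OC | intermediate (not isolated)
18 | 7,2',4'-tris-O-tert-butyldimethylsilyl dehydroglyasperin C, i.e. 7-(tert-butyldimethylsilyloxy)-3-[2,4-bis(tert-butyldimethylsilyloxy)phenyl]-5-methoxy-6-(3-methylbut-2-enyl)-2H-chromene | COc1c2c(cc(O[Si](C)(C)C(C)(C)C)c1CC=C(C)C)OCC(c1ccc(O[Si](C)(C)C(C)(C)C)cc1O[Si](C)(C)C(C)(C)C)=C2 | intermediate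
19 | dehydroglyasperin C, i.e. 4-[7-hydroxy-5-methoxy-6-(3-methylbut-2-enyl)-2H-chromen-3-yl]benzene-1,3-diol | COc1c2c(cc(O)c1CC=C(C)C)OCC(c1ccc(O)cc1O)=C2 | target

## Step count and least certain steps

Total step count: 13. Longest linear sequence: 9 steps (steps 1 to 7, 12 and 13). The boronic acid branch has 4 steps (8 to 11).

Step 12 (key step). The most likely failure is stalling of the boron-to-carbon transfer. The iminium carbon lies between two ortho substituents and is deactivated by three oxygen donors, and the migrating carbon is fully substituted. Protodeboronation of 15 by the water set free on iminium formation may then outrun the transfer. The fallback sets out from 10 and 13 and makes C3–C4 by carbonyl addition. A Nozaki–Hiyama–Kishi coupling (CrCl2 in excess, catalytic NiCl2, DMF, rt) should add the 1-arylvinyl group of 13 to the formyl carbon of 10 through a non-basic vinylchromium species. This should give the allylic alcohol 5-(tert-butyldimethylsilyloxy)-2-{2-[2,4-bis(tert-butyldimethylsilyloxy)phenyl]-1-hydroxyprop-2-enyl}-3-methoxy-4-(3-methylbut-2-enyl)phenol F1. Warming F1 in toluene with a trace of pyridinium p-toluenesulfonate should ionise the doubly activated benzylic alcohol to the same quinone methide 17, which closes to 18, where the route is rejoined.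

Step 11. The free, electron-rich 1-arylvinylboronic acid may undergo protodeboronation or polymerisation during the aqueous oxidative cleavage, or the ester may hydrolyse incompletely. The fallback sets out from 14. Transesterification with diethanolamine in Et2O should precipitate the storable adduct 2-{1-[2,4-bis(tert-butyldimethylsilyloxy)phenyl]ethenyl}-1,3,6,2-dioxazaborocane F2. A short two-phase hydrolysis of F2 (dilute aqueous HCl/Et2O, 0 °C) just before the key step releases 15, where the route is rejoined.

Step 9. The ortho silyl group may transfer from the aryl oxygen to the enolate oxygen through a six-membered transition state before sulfonylation, and the electron-rich enol triflate may hydrolyse on work-up. The fallback sets out from 12 and avoids the enolate. (PhO)3P/Br2 with Et3N in CH2Cl2 (−60 °C to rt) should convert the ketone into the vinyl bromide 1-bromo-1-[2,4-bis(tert-butyldimethylsilyloxy)phenyl]ethene F3. Miyaura borylation of F3 under the conditions of step 10 comes back to the route at 14.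

Step 6. Acid may add the freed phenol to the prenyl double bond (chroman ring closure) before the second, slower acetal is cleaved. The fallback sets out from 8 and replaces Brønsted acid hydrolysis by acetal-to-silyl exchange. Me3SiOTf with 2,2'-bipyridyl in MeCN at 0 °C should turn both aryl methoxymethyl ethers into trimethylsilyl ethers in a buffered aprotic medium, giving 2-methoxy-3-(3-methylbut-2-enyl)-4,6-bis(trimethylsilyloxy)benzaldehyde F4. Stirring F4 with aqueous NaHCO3 in MeOH hydrolyses the labile silyl ethers and comes back to the route at 9.

Step 2. Conversion may be low, because the phenoxide is hydrogen-bonded and flanked by the formyl group, while 3 is consumed by base-induced loss of HCl. The fallback sets out from 2 and uses a Tsuji–Trost O-allylation in place of propargylation and hydrogenation. With tert-butyl 2-methylbut-3-en-2-yl carbonate F5 (from 2-methylbut-3-en-2-ol and Boc2O) and Pd(PPh3)4 in THF at 0 °C, zerovalent palladium forms the allyl complex. The phenoxide should attack its tertiary terminus under kinetic control, which comes back to the route at 5 and bypasses 4 and step 3.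

## Further compounds

F1 | step 12 | 5-(tert-butyldimethylsilyloxy)-2-{2-[2,4-bis(tert-butyldimethylsilyloxy)phenyl]-1-hydroxyprop-2-enyl}-3-methoxy-4-(3-methylbut-2-enyl)phenol (racemic) | COc1c(C(O)C(=C)c2ccc(O[Si](C)(C)C(C)(C)C)cc2O[Si](C)(C)C(C)(C)C)c(O)cc(O[Si](C)(C)C(C)(C)C)c1CC=C(C)C
F2 | step 11 | 2-{1-[2,4-bis(tert-butyldimethylsilyloxy)phenyl]ethenyl}-1,3,6,2-dioxazaborocane | C=C(B1OCCNCCO1)c1ccc(O[Si](C)(C)C(C)(C)C)cc1O[Si](C)(C)C(C)(C)C
F3 | step 9 | 1-bromo-1-[2,4-bis(tert-butyldimethylsilyloxy)phenyl]ethene | C=C(Br)c1ccc(O[Si](C)(C)C(C)(C)C)cc1O[Si](C)(C)C(C)(C)C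
F4 | step 6 | 2-methoxy-3-(3-methylbut-2-enyl)-4,6-bis(trimethylsilyloxy)benzaldehyde | O=Cc1c(OC)c(CC=C(C)C)c(O[Si](C)(C)C)cc1O[Si](C)(C)C
F5 | step 2 | tert-butyl 2-methylbut-3-en-2-yl carbonate | C=CC(C)(C)OC(=O)OC(C)(C)C
A1 | alternative 1 | cis-3,9-bis(tert-butyldimethylsilyloxy)-1-methoxy-2-(3-methylbut-2-enyl)pterocarpan (racemic, one enantiomer drawn) | COc1c2c(cc(O[Si](C)(C)C(C)(C)C)c1CC=C(C)C)OC[C@@H]1c3ccc(O[Si](C)(C)C(C)(C)C)cc3O[C@H]21
A2 | alternative 1 | 7-(tert-butyldimethylsilyloxy)-5-methoxy-6-(3-methylbut-2-enyl)-2H-chromene | COc1c2c(cc(O[Si](C)(C)C(C)(C)C)c1CC=C(C)C)OCC=C2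
A3 | alternative 1 | 5-(tert-butyldimethylsilyloxy)-2-iodophenol | Oc1cc(O[Si](C)(C)C(C)(C)C)ccc1I
A4 | alternative 2 | 3-[2,4-bis(pivaloyloxy)phenyl]-5,7-dihydroxychromenylium chloride | Oc1cc(O)c2cc(-c3ccc(OC(=O)C(C)(C)C)cc3OC(=O)C(C)(C)C)c[o+]c2c1.[Cl-]
A5 | alternative 2 | 2-[2,4-bis(pivaloyloxy)phenyl]malonaldehyde | O=CC(C=O)c1ccc(OC(=O)C(C)(C)C)cc1OC(=O)C(C)(C)C
A6 | alternative 2 | phloroglucinol | Oc1cc(O)cc(O)c1
A7 | alternative 3 | 2',4'-bis-O-triisopropylsilyl dehydroglyasperin C | COc1c2c(cc(O)c1CC=C(C)C)OCC(c1ccc(O[Si](C(C)C)(C(C)C)C(C)C)cc1O[Si](C(C)C)(C(C)C)C(C)C)=C2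
A8 | alternative 3 | (Z)-2-[2,4-bis(triisopropylsilyloxy)phenyl]-5-methoxypent-2-en-4-ynyl 7-methyl-3-oxooct-6-enoate | COC#C/C=C(/c1ccc(O[Si](C(C)C)(C(C)C)C(C)C)cc1O[Si](C(C)C)(C(C)C)C(C)C)COC(=O)CC(=O)CCC=C(C)C
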